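**Plan**

- Labels: C7 is the carbinol carbon carrying ring A (the syringyl ring), C8 carries the hydroxymethyl carbon C9, ring B is the benzo ring of the benzodioxane and ring C is the resorcinol ring. The target is the (7R,8R) trans compound, (2R,3R) in benzodioxine numbering.
- Retrosynthesis: the stilbene C=C between ring B and ring C is cut first (Horner–Wadsworth–Emmons). Then the bond from the C7 oxygen to ring B, then the C8–O bond to ring B (phenoxide alkylation), then C8–C9 (Claisen condensation).
- Enabling feature: in the 1,4-dioxane ring the C7 oxygen is bound to an sp2 carbon of ring B that is ortho to the carbon bearing the C8 oxygen. This aryl–oxygen bond can therefore be made last, from a free C7 hydroxyl and an ortho C–Br bond, without touching a bond at C7 or C8.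
- Forward: acetosyringone is extended to an α-aryloxy β-keto ester (chain first). One transfer hydrogenation sets both carbinol centres. The dioxane ring, the only ring formed, is closed by copper-catalysed O-arylation, and ring C is attached last.
- Stereochemistry: C7 (R) comes from the (S,S)-TsDPEN ruthenium catalyst and C8 from the syn-selective dynamic kinetic resolution in the same step. Both are retained in the ring closure. The E alkene comes from the phosphonate olefination.

Key step: step 8

Step 1
Reactants: 1 acetosyringone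
Product: 2 1-[3,5-dimethoxy-4-(methoxymethoxy)phenyl]ethan-1-one
Conditions: MOMCl, iPr2NEt, CH2Cl2, 0 °C to rt
Reagents that add atoms: chloromethyl methyl ether (MOMCl), COCCl
Why: O-alkylation of the phenol by the reactive α-chloro ether (Williamson-type) should give the MOM acetal, which tolerates the basic, hydridic and copper-mediated steps ahead and is removed by acid at the end.

Step 2
Reactants: 2 1-[3,5-dimethoxy-4-(methoxymethoxy)phenyl]ethan-1-one
Product: 3 methyl 3-[3,5-dimethoxy-4-(methoxymethoxy)phenyl]-3-oxopropanoate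
Conditions: NaH, (MeO)2CO, toluene, reflux; then cold 1 M HCl quench
Reagents that add atoms: dimethyl carbonate, COC(=O)OC
Why: crossed Claisen condensation of the methyl ketone enolate with dimethyl carbonate, driven by irreversible deprotonation of the β-keto ester formed, should add the future C9 carbon.

Step 3
Reactants: 3 methyl 3-[3,5-dimethoxy-4-(methoxymethoxy)phenyl]-3-oxopropanoate
Product: 4 methyl 2-bromo-3-[3,5-dimethoxy-4-(methoxymethoxy)phenyl]-3-oxopropanoate (racemic)
Conditions: NBS (1.05 equiv), NH4OAc (10 mol %), Et2O, rt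
Reagents that add atoms: N-bromosuccinimide, O=C1CCC(=O)N1Br
Why: electrophilic α-bromination through the enol of the β-keto ester should be far faster than bromination of ring A, which is deactivated by its acyl group.

Step 4
Reactants: 4 methyl 2-bromo-3-[3,5-dimethoxy-4-(methoxymethoxy)phenyl]-3-oxopropanoate; 5 methyl 3-bromo-4-hydroxybenzoate
Product: 6 methyl 3-bromo-4-({1-[3,5-dimethoxy-4-(methoxymethoxy)phenyl]-3-methoxy-1,3-dioxopropan-2-yl}oxy)benzoate (racemic α-aryloxy β-keto ester)
Conditions: K2CO3, acetone, 0 °C to rt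
Reagents that add atoms: none
Why: SN2 displacement of the doubly activated α-bromide by the phenoxide (Williamson ether synthesis) should form the C8–O bond to ring B, with the bromine of 5 placed ortho to that oxygen and meta to the ester.

Step 5
Reactants: 6 methyl 3-bromo-4-({1-[3,5-dimethoxy-4-(methoxymethoxy)phenyl]-3-methoxy-1,3-dioxopropan-2-yl}oxy)benzoate
Product: 7 methyl (2S,3R)-2-[2-bromo-4-(methoxycarbonyl)phenoxy]-3-[3,5-dimethoxy-4-(methoxymethoxy)phenyl]-3-hydroxypropanoate (syn hydroxy diester; C7 is R, and C8 is S in this ester only because of the CIP ranking of the ester carbon)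
Conditions: RuCl(p-cymene)[(S,S)-TsDPEN] (2 mol %), HCO2H/Et3N (5:2), CH2Cl2, 30 °C
Reagents that add atoms: none
Why: Noyori–Ikariya asymmetric transfer hydrogenation with dynamic kinetic resolution, a reaction type established for α-oxygenated β-keto esters, should deliver hydride to one ketone face under catalyst control (aryl CH/π contact in the six-membered transition state, giving 7R) while the acidic C8–H epimerises rapidly in the formate/amine medium, so that only the C8 epimer leading to the syn (threo) product is reduced.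

Step 6
Reactants: 7 methyl (2S,3R)-2-[2-bromo-4-(methoxycarbonyl)phenoxy]-3-[3,5-dimethoxy-4-(methoxymethoxy)phenyl]-3-hydroxypropanoate
Product: 8 (1R,2R)-2-[2-bromo-4-(hydroxymethyl)phenoxy]-1-[3,5-dimethoxy-4-(methoxymethoxy)phenyl]propane-1,3-diol
Conditions: LiAlH4, THF, 0 °C; then Na2SO4·10H2O
Reagents that add atoms: none
Why: hydride reduction of both methyl esters to primary alcohols should be fast at 0 °C, where the aryl bromide and the MOM acetal are inert, and it touches neither stereocentre (the C8 descriptor changes to R only through the CIP ranking).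

Step 7
Reactants: 8 (1R,2R)-2-[2-bromo-4-(hydroxymethyl)phenoxy]-1-[3,5-dimethoxy-4-(methoxymethoxy)phenyl]propane-1,3-diol
Product: 9 (1R,2R)-2-[2-bromo-4-({[tert-butyl(dimethyl)silyl]oxy}methyl)phenoxy]-3-{[tert-butyl(dimethyl)silyl]oxy}-1-[3,5-dimethoxy-4-(methoxymethoxy)phenyl]propan-1-ol (threo C7 alcohol, C8 2-bromoaryl ether)
Conditions: TBSCl (2.2 equiv), imidazole, CH2Cl2, 0 °C
Reagents that add atoms: tert-butyldimethylsilyl chloride, CC(C)(C)[Si](C)(C)Cl
Why: imidazole-promoted silylation should take the two primary hydroxyls much faster than the hindered secondary benzylic C7 hydroxyl, leaving that one alcohol free for the ring closure.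

Step 8
Reactants: 9 (1R,2R)-2-[2-bromo-4-({[tert-butyl(dimethyl)silyl]oxy}methyl)phenoxy]-3-{[tert-butyl(dimethyl)silyl]oxy}-1-[3,5-dimethoxy-4-(methoxymethoxy)phenyl]propan-1-ol
Product: 10 tert-butyl{[(2R,3R)-2-({[tert-butyl(dimethyl)silyl]oxy}methyl)-3-[3,5-dimethoxy-4-(methoxymethoxy)phenyl]-2,3-dihydro-1,4-benzodioxin-6-yl]methoxy}dimethylsilane (trans benzodioxane bis-silyl ether)
Conditions: CuI (10 mol %), 3,4,7,8-tetramethyl-1,10-phenanthroline (20 mol %), Cs2CO3, toluene, 110 °C
Reagents that add atoms: none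
Why: Cs2CO3 deprotonates the C7 hydroxyl, and the phenanthroline-bound monovalent copper alkoxide inserts into the neighbouring C–Br bond of ring B to give a seven-membered trivalent copper metallacycle, from which C–O reductive elimination releases the aryl ether and returns the catalyst. The closest known reaction type is the Ullmann-type copper-catalysed intramolecular O-arylation of secondary alcohols by ortho-halo aryl ethers, which gives chromans and 2-substituted 1,4-benzodioxanes. The 1,4-dioxane ring closes in a six-membered exo mode, the C7 oxygen bonding to the ipso carbon of ring B with bromide as the exocyclic leaving group. No stereocentre is created: neither the C7–O nor the C8–O bond is broken, so the (7R,8R) threo arrangement of 9 should be carried unchanged into the trans ring of 10. The step needs selectivity for one oxygen and one ring B carbon; the first is secured because the C7 hydroxyl is the only free hydroxyl (both primary alcohols are silylated, the ring A phenol is a MOM ether), the second because bromine sits ortho to the C8 ether oxygen, which lies para to the CH2OTBS carbon as fixed by benzoate 5.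

Step 9
Reactants: 10 tert-butyl{[(2R,3R)-2-({[tert-butyl(dimethyl)silyl]oxy}methyl)-3-[3,5-dimethoxy-4-(methoxymethoxy)phenyl]-2,3-dihydro-1,4-benzodioxin-6-yl]methoxy}dimethylsilane
Product: 11 [(2R,3R)-3-[3,5-dimethoxy-4-(methoxymethoxy)phenyl]-2,3-dihydro-1,4-benzodioxine-2,6-diyl]dimethanol
Conditions: TBAF, THF, 0 °C to rt
Reagents that add atoms: none
Why: fluoride-induced desilylation, driven by the strength of the Si–F bond, should free both primary alcohols without affecting the MOM acetal or the dioxane ring.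

Step 10
Reactants: 11 [(2R,3R)-3-[3,5-dimethoxy-4-(methoxymethoxy)phenyl]-2,3-dihydro-1,4-benzodioxine-2,6-diyl]dimethanol
Product: 12 (2R,3R)-3-[3,5-dimethoxy-4-(methoxymethoxy)phenyl]-2-(hydroxymethyl)-2,3-dihydro-1,4-benzodioxine-6-carbaldehyde
Conditions: MnO2, CH2Cl2, rt
Reagents that add atoms: none
Why: MnO2 oxidises benzylic alcohols selectively, so the ring B carbinol should go to the aldehyde while the saturated C9 alcohol stays untouched.

Step 11
Reactants: 13 3,5-dihydroxybenzyl alcohol
Product: 14 [3,5-bis(methoxymethoxy)phenyl]methanol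
Conditions: MOMCl (2.1 equiv), K2CO3, acetone, 0 °C to rt
Reagents that add atoms: chloromethyl methyl ether (MOMCl), COCCl
Why: K2CO3 deprotonates only the two phenols, whose phenoxides should outcompete the neutral benzylic alcohol for a stoichiometric amount of MOMCl (chemoselective Williamson-type O-alkylation).

Step 12
Reactants: 14 [3,5-bis(methoxymethoxy)phenyl]methanol
Product: 15 1-(bromomethyl)-3,5-bis(methoxymethoxy)benzene
Conditions: CBr4, PPh3, CH2Cl2, 0 °C
Reagents that add atoms: carbon tetrabromide, BrC(Br)(Br)Br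
Why: the Appel reaction converts the benzylic alcohol into the bromide through an alkoxyphosphonium ion under neutral conditions that the MOM acetals tolerate.

Step 13
Reactants: 15 1-(bromomethyl)-3,5-bis(methoxymethoxy)benzene
Product: 16 diethyl {[3,5-bis(methoxymethoxy)phenyl]methyl}phosphonate
Conditions: P(OEt)3 (neat), 130 °C
Reagents that add atoms: triethyl phosphite, CCOP(OCC)OCC
Why: Michaelis–Arbuzov reaction of the benzylic bromide with triethyl phosphite (SN2 at carbon, then dealkylation of the phosphonium ion by bromide) should give the phosphonate.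

Step 14
Reactants: 12 (2R,3R)-3-[3,5-dimethoxy-4-(methoxymethoxy)phenyl]-2-(hydroxymethyl)-2,3-dihydro-1,4-benzodioxine-6-carbaldehyde; 16 diethyl {[3,5-bis(methoxymethoxy)phenyl]methyl}phosphonate
Product: 17 [(2R,3R)-6-{(E)-2-[3,5-bis(methoxymethoxy)phenyl]ethenyl}-3-[3,5-dimethoxy-4-(methoxymethoxy)phenyl]-2,3-dihydro-1,4-benzodioxin-2-yl]methanol
Conditions: KOtBu (2.5 equiv), THF, 0 °C to rt
Reagents that add atoms: none
Why: Horner–Wadsworth–Emmons olefination of the aryl aldehyde with the benzylic phosphonate anion should give the E stilbene through reversible addition and elimination from the anti oxaphosphetane, the extra base covering the free C9 hydroxyl and the MOM ether on ring A preventing phenoxide-driven opening at C7.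

Step 15
Reactants: 17 [(2R,3R)-6-{(E)-2-[3,5-bis(methoxymethoxy)phenyl]ethenyl}-3-[3,5-dimethoxy-4-(methoxymethoxy)phenyl]-2,3-dihydro-1,4-benzodioxin-2-yl]methanol
Product: 18 5-[(E)-2-[(2R,3R)-3-(4-hydroxy-3,5-dimethoxyphenyl)-2-(hydroxymethyl)-2,3-dihydro-1,4-benzodioxin-6-yl]ethenyl]benzene-1,3-diol
Conditions: 3 M aq HCl/MeOH, 40 °C
Reagents that add atoms: none
Why: acid-catalysed transacetalisation in methanol should remove all three MOM groups under conditions mild enough to leave the aryl ether bonds of the dioxane ring and the E alkene intact.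

**Compound list**

1 | acetosyringone, 1-(4-hydroxy-3,5-dimethoxyphenyl)ethan-1-one | CC(=O)c1cc(OC)c(O)c(OC)c1 | starting material
2 | 1-[3,5-dimethoxy-4-(methoxymethoxy)phenyl]ethan-1-one | CC(=O)c1cc(OC)c(OCOC)c(OC)c1 | intermediate
3 | methyl 3-[3,5-dimethoxy-4-(methoxymethoxy)phenyl]-3-oxopropanoate | COC(=O)CC(=O)c1cc(OC)c(OCOC)c(OC)c1 | intermediate
4 | methyl 2-bromo-3-[3,5-dimethoxy-4-(methoxymethoxy)phenyl]-3-oxopropanoate (racemic) | COC(=O)C(Br)C(=O)c1cc(OC)c(OCOC)c(OC)c1 | intermediate
5 | methyl 3-bromo-4-hydroxybenzoate | COC(=O)c1ccc(O)c(Br)c1 | starting material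
6 | methyl 3-bromo-4-({1-[3,5-dimethoxy-4-(methoxymethoxy)phenyl]-3-methoxy-1,3-dioxopropan-2-yl}oxy)benzoate (racemic) | COC(=O)C(Oc1ccc(C(=O)OC)cc1Br)C(=O)c1cc(OC)c(OCOC)c(OC)c1 | intermediate
7 | methyl (2S,3R)-2-[2-bromo-4-(methoxycarbonyl)phenoxy]-3-[3,5-dimethoxy-4-(methoxymethoxy)phenyl]-3-hydroxypropanoate | COc1cc([C@@H](O)[C@@H](C(=O)OC)Oc2ccc(C(=O)OC)cc2Br)cc(OC)c1OCOC | intermediate
8 | (1R,2R)-2-[2-bromo-4-(hydroxymethyl)phenoxy]-1-[3,5-dimethoxy-4-(methoxymethoxy)phenyl]propane-1,3-diol | COc1cc([C@@H](O)[C@@H](CO)Oc2ccc(CO)cc2Br)cc(OC)c1OCOC | intermediate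
9 | (1R,2R)-2-[2-bromo-4-({[tert-butyl(dimethyl)silyl]oxy}methyl)phenoxy]-3-{[tert-butyl(dimethyl)silyl]oxy}-1-[3,5-dimethoxy-4-(methoxymethoxy)phenyl]propan-1-ol | COc1cc([C@@H](O)[C@@H](CO[Si](C)(C)C(C)(C)C)Oc2ccc(CO[Si](C)(C)C(C)(C)C)cc2Br)cc(OC)c1OCOC | intermediate
10 | tert-butyl{[(2R,3R)-2-({[tert-butyl(dimethyl)silyl]oxy}methyl)-3-[3,5-dimethoxy-4-(methoxymethoxy)phenyl]-2,3-dihydro-1,4-benzodioxin-6-yl]methoxy}dimethylsilane | COc1cc([C@H]2Oc3cc(CO[Si](C)(C)C(C)(C)C)ccc3O[C@@H]2CO[Si](C)(C)C(C)(C)C)cc(OC)c1OCOC | intermediate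
11 | [(2R,3R)-3-[3,5-dimethoxy-4-(methoxymethoxy)phenyl]-2,3-dihydro-1,4-benzodioxine-2,6-diyl]dimethanol | COc1cc([C@H]2Oc3cc(CO)ccc3O[C@@H]2CO)cc(OC)c1OCOC | intermediate
12 | (2R,3R)-3-[3,5-dimethoxy-4-(methoxymethoxy)phenyl]-2-(hydroxymethyl)-2,3-dihydro-1,4-benzodioxine-6-carbaldehyde | COc1cc([C@H]2Oc3cc(C=O)ccc3O[C@@H]2CO)cc(OC)c1OCOC | intermediate
13 | 3,5-dihydroxybenzyl alcohol | OCc1cc(O)cc(O)c1 | starting material
14 | [3,5-bis(methoxymethoxy)phenyl]methanol | COCOc1cc(CO)cc(OCOC)c1 | intermediate
15 | 1-(bromomethyl)-3,5-bis(methoxymethoxy)benzene | COCOc1cc(CBr)cc(OCOC)c1 | intermediate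
16 | diethyl {[3,5-bis(methoxymethoxy)phenyl]methyl}phosphonate | CCOP(=O)(Cc1cc(OCOC)cc(OCOC)c1)OCC | intermediate
17 | [(2R,3R)-6-{(E)-2-[3,5-bis(methoxymethoxy)phenyl]ethenyl}-3-[3,5-dimethoxy-4-(methoxymethoxy)phenyl]-2,3-dihydro-1,4-benzodioxin-2-yl]methanol | COc1cc([C@H]2Oc3cc(/C=C/c4cc(OCOC)cc(OCOC)c4)ccc3O[C@@H]2CO)cc(OC)c1OCOC | intermediate
18 | 5-[(E)-2-[(2R,3R)-3-(4-hydroxy-3,5-dimethoxyphenyl)-2-(hydroxymethyl)-2,3-dihydro-1,4-benzodioxin-6-yl]ethenyl]benzene-1,3-diol | COc1cc([C@H]2Oc3cc(/C=C/c4cc(O)cc(O)c4)ccc3O[C@@H]2CO)cc(OC)c1O | target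

**Step count**

Total: 15 steps. Longest linear sequence: 12 steps (steps 1 to 10, then 14 and 15); steps 11 to 13 are the phosphonate branch.

**Steps most likely to fail**

Step 8 (ring closure).
- What may go wrong: the copper alkoxide of the hindered secondary benzylic alcohol may insert only slowly into the electron-rich, ortho-alkoxy C–Br bond. At 110 °C protodebromination could then compete, as could base-induced silyl migration from the C9 oxygen to the C7 oxygen, which would free the C9 hydroxyl for a seven-membered closure.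
- Fallback: it reverses the polarity, making ring B the oxygen nucleophile and C7 the electrophile. It sets out from 9 and returns at 10. Mitsunobu esterification of 9 with 4-nitrobenzoic acid (PPh3, DIAD, THF) would invert C7 to give the (7S) 4-nitrobenzoate F1. K2CO3 in MeOH would release the erythro (7S,8R) alcohol F2. Miyaura borylation (PdCl2(dppf), bis(pinacolato)diboron, KOAc, dioxane, 90 °C) would turn the C–Br bond into the aryl pinacol boronate F3, and NaBO3·4H2O in THF/H2O would oxidise it to the catechol monoether phenol F4. Intramolecular Mitsunobu etherification (PPh3, DIAD, THF) would then close the dioxane ring with a second inversion at C7, arriving at the same (7R,8R) trans compound 10.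

Step 5 (transfer hydrogenation).
- What may go wrong: C8 epimerisation may not keep pace with reduction, or the aryloxy group may discriminate poorly between the syn and anti transition states, eroding diastereo- and enantioselectivity. Hydride transfer to the electron-rich aryl ketone may also be slow.
- Fallback: it replaces catalyst control by an auxiliary-controlled aldol that forms the C7–C8 bond. It sets out from 5 and returns at 8. Syringaldehyde would be protected (MOMCl, iPr2NEt) as 3,5-dimethoxy-4-(methoxymethoxy)benzaldehyde F5. Phenol 5 would be O-alkylated with (S)-4-benzyl-3-(bromoacetyl)oxazolidin-2-one (K2CO3, acetone) to the aryloxyacetyl imide F6. Its dibutylboron Z-enolate (Bu2BOTf, iPr2NEt, CH2Cl2, −78 °C) would add to F5 through the chair transition state of the Evans syn aldol to give the (2S,3R) aldol adduct F7, the auxiliary fixing both centres. LiBH4 (THF/MeOH, 0 °C) would remove the auxiliary reductively to give the diol ester F8, and LiAlH4 (THF, 0 °C) would reduce the benzoate to reach triol 8.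

Step 4 (phenoxide alkylation).
- What may go wrong: halophilic attack of the phenoxide on bromine would return keto ester 3 by reductive debromination, and C-alkylation or slow substitution at the crowded α-carbon are also possible.
- Fallback: it forms the C8–O bond by carbenoid insertion and no longer needs bromide 4. It sets out from 3 and returns at 6. Regitz diazo transfer (4-acetamidobenzenesulfonyl azide, Et3N, MeCN) would give the diazo keto ester F9. Rh2(OAc)4-catalysed O–H insertion of its carbenoid into phenol 5 (CH2Cl2, rt to reflux) would give 6 directly.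

Further compounds
F1 | step 8 | (1S,2R)-2-[2-bromo-4-({[tert-butyl(dimethyl)silyl]oxy}methyl)phenoxy]-3-{[tert-butyl(dimethyl)silyl]oxy}-1-[3,5-dimethoxy-4-(methoxymethoxy)phenyl]propyl 4-nitrobenzoate | COc1cc([C@H](OC(=O)c2ccc(cc2)[N+](=O)[O-])[C@@H](CO[Si](C)(C)C(C)(C)C)Oc3ccc(CO[Si](C)(C)C(C)(C)C)cc3Br)cc(OC)c1OCOC
F2 | step 8 | (1S,2R)-2-[2-bromo-4-({[tert-butyl(dimethyl)silyl]oxy}methyl)phenoxy]-3-{[tert-butyl(dimethyl)silyl]oxy}-1-[3,5-dimethoxy-4-(methoxymethoxy)phenyl]propan-1-ol (C7 epimer of 9) | COc1cc([C@H](O)[C@@H](CO[Si](C)(C)C(C)(C)C)Oc2ccc(CO[Si](C)(C)C(C)(C)C)cc2Br)cc(OC)c1OCOC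
F3 | step 8 | (1S,2R)-3-{[tert-butyl(dimethyl)silyl]oxy}-2-[4-({[tert-butyl(dimethyl)silyl]oxy}methyl)-2-(4,4,5,5-tetramethyl-1,3,2-dioxaborolan-2-yl)phenoxy]-1-[3,5-dimethoxy-4-(methoxymethoxy)phenyl]propan-1-ol | COc1cc([C@H](O)[C@@H](CO[Si](C)(C)C(C)(C)C)Oc2ccc(CO[Si](C)(C)C(C)(C)C)cc2B3OC(C)(C)C(C)(C)O3)cc(OC)c1OCOC
F4 | step 8 | 2-{[(1S,2R)-3-{[tert-butyl(dimethyl)silyl]oxy}-1-[3,5-dimethoxy-4-(methoxymethoxy)phenyl]-1-hydroxypropan-2-yl]oxy}-5-({[tert-butyl(dimethyl)silyl]oxy}methyl)phenol | COc1cc([C@H](O)[C@@H](CO[Si](C)(C)C(C)(C)C)Oc2ccc(CO[Si](C)(C)C(C)(C)C)cc2O)cc(OC)c1OCOC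
F5 | step 5 | 3,5-dimethoxy-4-(methoxymethoxy)benzaldehyde | COCOc1c(OC)cc(C=O)cc1OC
F6 | step 5 | methyl 4-{2-[(4S)-4-benzyl-2-oxo-1,3-oxazolidin-3-yl]-2-oxoethoxy}-3-bromobenzoate | COC(=O)c1ccc(OCC(=O)N2[C@@H](Cc3ccccc3)COC2=O)c(Br)c1
F7 | step 5 | methyl 4-{[(1R,2S)-3-[(4S)-4-benzyl-2-oxo-1,3-oxazolidin-3-yl]-1-[3,5-dimethoxy-4-(methoxymethoxy)phenyl]-1-hydroxy-3-oxopropan-2-yl]oxy}-3-bromobenzoate | COc1cc([C@@H](O)[C@@H](C(=O)N2[C@@H](Cc3ccccc3)COC2=O)Oc4ccc(C(=O)OC)cc4Br)cc(OC)c1OCOC
F8 | step 5 | methyl 3-bromo-4-{[(1R,2R)-1-[3,5-dimethoxy-4-(methoxymethoxy)phenyl]-1,3-dihydroxypropan-2-yl]oxy}benzoate | COc1cc([C@@H](O)[C@@H](CO)Oc2ccc(C(=O)OC)cc2Br)cc(OC)c1OCOC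
F9 | step 4 | methyl 2-diazo-3-[3,5-dimethoxy-4-(methoxymethoxy)phenyl]-3-oxopropanoate | COC(=O)C(=[N+]=[N-])C(=O)c1cc(OC)c(OCOC)c(OC)c1
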